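What is left of the left-handed substrate says how far a flask has gone. Free catalyst and dissolved reagent turn each substrate into its own product, while gas feeds the reagent. In the dawn run, 33.7% remains at 25.0 min out of the 50 charged as left-handed substrate, so that run has spent 0.395 time constants. This count, the logarithm of left-handed substrate charged over left-handed substrate remaining, is the integral of the pseudo-first-order rate.

| flask | left-handed substrate | right-handed substrate | gas | free catalyst | remark | time |
|---|---|---|---|---|---|---|
| autumn | 0.11 M | 0.11 M | 4.6 mM (held) | 11 mM | the very flask that is asked about, followed so far |  |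
| dawn | 0.055 M | 0.055 M | 4.6 mM (held) | 11 mM | run made earlier |  |
| flask | 0.11 M | 0.11 M | 4.6 mM (held) | 11 mM |  | 25 min |

| run | time / min | left-handed product / % | right-handed product / % | left-handed substrate / % |
|---|---|---|---|---|
| autumn | 0.667 | 0.4 | 0 | 49.7 |
| autumn | 1.33 | 0 | 0 | 49.5 |
| autumn | 2.00 | 0.9 | 0 | 49.1 |
| autumn | 3.00 | 1.1 | 0.6 | 48.7 |
| autumn | 4.00 | 2.2 | 0 | 47.9 |
| autumn | 5.00 | 3.1 | 0 | 46.7 |
| dawn | 2.00 | 0.6 | 0.2 | 48.4 |
| dawn | 3.00 | 1.4 | 0.4 | 48.1 |
| dawn | 5.00 | 3.3 | 0 | 46.2 |
| dawn | 8.00 | 6.1 | 0.1 | 44.5 |
| dawn | 10.0 | 8.0 | 0.3 | 42.3 |
| dawn | 15.0 | 10.8 | 0.5 | 38.9 |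
| dawn | 25.0 | 16.8 | 0.2 | 33.7 |

(readings scatter by 0.3 percentage points)

* excess of left-handed product over right-handed product in the product at 30 s
* excess of left-handed product over right-handed product in the product at 25 min
* part of the left-handed substrate and right-handed substrate charged together that has reacted at 25 min

- free catalyst is single-handed; left-handed substrate and right-handed substrate are mirror images of each other, charged as a racemate, each of them at the stated concentration
- at the start none of reagent is dissolved
- the numbers in the tables scatter with a standard deviation of 0.3 percentage points
- steps under discussion: 2 free catalyst -> spent catalyst; gas <-> reagent; free catalyst <-> dormant form; reagent + free catalyst + left-handed substrate -> free catalyst + left-handed product; reagent + free catalyst + right-handed substrate -> free catalyst + right-handed product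
- an excess is the difference of the two amounts in percent of their sum
- an excess is below zero if the other one leads

The dawn rate reads 0.0176 min⁻¹ between 5.00 min and 10.0 min, but 0.0143 min⁻¹ between 15.0 min and 25.0 min, a slowing by a factor of 0.813, as far as the scatter lets us read it. The logarithm has already taken out the substrate's own decline, and among the steps under discussion free catalyst leaving the round is our candidate for this slowing. The dawn count holds this slowing and the start with no reagent dissolved, so we keep it whole.

Doubling the substrate gives a second factor. At 5.00 min the autumn count is 0.864 of the dawn count at the same time, a weak reading given the scatter of 0.3 percentage points. Carrying this factor from 5.00 min to 25 min is our assumption; it makes our estimate of the count for the flask 0.341, which means 14.4% reacted.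

The forecast differs: it says “the reaction is about first order in substrate”, takes a count of 0.38, and gives 16% reacted, with excesses of 95.5% and 94.8%.

The flask gives excesses of 98.7% at 30 s and 98.5% at 25 min, with 13.8% reacted at 25 min.

    2 free catalyst → spent catalyst (k = 0.0130 M⁻¹ s⁻¹)
    gas ⇌ reagent, rate k2*(csat - [reagent]) (kL = 0.0116 s⁻¹)
    free catalyst ⇌ dormant form (K = 1.30, k = 1.06 × 10⁻⁴ s⁻¹)
    reagent + free catalyst + left-handed substrate → free catalyst + left-handed product (k = 9.47 M⁻² s⁻¹)
    reagent + free catalyst + right-handed substrate → free catalyst + right-handed product (k = 0.0618 M⁻² s⁻¹)

By 25.0 min the flask has spent 0.320 time constants, 0.810 of the count read in the dawn run. In this flask the half-life of reagent by the left-handed step as charged, 1.0 min, about equals the half-life of its uptake from the gas, 0.996 min, and c(reagent) stands at half of saturation, 0.00230 M, at 2.50 min. The neighbour flask, with 0.0044 M of free catalyst, 0.400 of this flask's charge, has spent 0.179 time constants, 0.559 of this flask's count, with 8.23% reacted.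

(The readings were computed on assumed constants, noise included.)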